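(Readings and results were generated by integration on assumed constants; noise was put on by code.)

The trap in these runs is to take the Q and X you can read for the whole of what E has become, when solid E, dissolved L and the bis adduct J stand unread in the flask.

| setting | violet | amber | green | noon | dusk |
|---|---|---|---|---|---|
| E | 0.25 M | 0.25 M | 0.25 M | 0.25 M | 0.25 M |
| D | 0.12 M | 0.28 M | 0.56 M | 0.125 M | 0.750 M |
| remark | run made earlier | run made earlier | run made earlier |  |  |
| time |  |  |  | 50 min | 50 min |

| run | time / min | Q / % | X / % |
|---|---|---|---|
| violet | 4.00 | 0.5 | 0 |
| violet | 12.0 | 1.2 | 2.3 |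
| violet | 25.0 | 6.7 | 4.6 |
| violet | 40.0 | 12.3 | 5.9 |
| violet | 50.0 | 13.9 | 7.7 |
| amber | 10.0 | 4.0 | 1.9 |
| amber | 20.0 | 9.0 | 6.0 |
| amber | 30.0 | 13.7 | 6.7 |
| amber | 40.0 | 17.5 | 7.7 |
| amber | 50.0 | 21.6 | 9.7 |
| green | 10.0 | 4.2 | 1.8 |
| green | 20.0 | 10.3 | 4.5 |
| green | 30.0 | 14.6 | 5.8 |
| green | 40.0 | 18.2 | 5.8 |
| green | 50.0 | 20.8 | 7.5 |

(scatter of a reading: 0.5 percentage points)

- solid, in amounts per volume of the solution: E
- steps under discussion: L + D -> X; L + D -> Q; D + X -> J; D + Q -> J; E <-> L
- at the start none of E is in solution

- which of these holds the largest part of the E at the end of noon (E / Q / X / J)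
- which of these holds the largest part of the E at the end of dusk (E / Q / X / J)
- amount of Q at the end of noon, in percent of the E charged

Build the flask up one process at a time and carry one number through it, the apparent reaction order of Q in D, which violet and amber put at 0.520: the slope of ln Q against ln c(D) at a fixed time. With L + D → Q running by itself at a steady c(L) and with little of D used, that slope is 1, and you read less than that. Add the dissolving of E, a feed that starts from nothing in solution and in whose step D takes no part, and a slope below 1 becomes possible. Noon has 1.04 times the D of violet, so if you hold the order fixed over that small step, the 13.9% of Q read in violet at 50.0 min becomes 14.2%, and that is my number for noon.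

Now add D + X → J and D + Q → J. From amber to green c(D) is twice as high, yet the same slope reads −0.0544, and the sum of Q and X goes down from 31.3% to 28.3%, a drop of 3 percentage points against a scatter of 0.5 points on each reading. A sum that falls as D rises means to me that Q and X are going on to J, so for dusk I expect J ahead of E, as a judgement without a figure.

The forecast, made from the same runs, gives E for noon with 14.5% of Q, and E for dusk, holding that “undissolved E should remain the largest portion”; I part from it at dusk.

    L + D → X (k = 0.130 /M/min)
    L + D → Q (k = 0.170 /M/min)
    D + X → J (k = 0.260 /M/min)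
    D + Q → J (k = 0.0860 /M/min)
    E ⇌ L, rate k5*(cs5 - [L]) while solid is left; crystals form when [L] > cs5 (solubility = 0.220 M, k = 0.0230 /min)

Among the four choices asked, the flask answers E for noon, with 28.7% still solid, 42.4% standing outside the choices as dissolved L, and Q at 14.4% beside my 14.2%, and it answers J for dusk, where J holds 54.0% and E 9.23%. In noon at 50.0 min, Q is made 5.81 times faster than it is used up, each step taken net, while J stands at 5.80%. Carried from noon to the neighbour charged with 0.50 M of D, the order gives 29.7% of Q; that flask holds 21.7%, with J at 38.3%.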